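## Structural features

The target is a dihydroflavonol: ring A, a benzene ring, is fused through C4a and C8a to ring C, a dihydropyran-4-one, and ring B, a 4-hydroxyphenyl group, is attached to C2 of ring C. Ring A carries four oxygen atoms in a 1,2,3,5 pattern, namely the ring oxygen O1 on C8a, a hydroxyl on C5 that is hydrogen-bonded to the C4 carbonyl, the only methyl ether on C6 and a hydroxyl on C7, while C8 bears hydrogen. C2 (R, bearing ring B) and C3 (R, bearing the acetoxy group) are neighbours on ring C and their substituents are trans. The C3 acetate is the one ester among four oxygen functions and lies alpha to the ketone, so base can hydrolyse it, epimerise C3 or eliminate acetic acid towards the flavone. The beta-aryloxy ketone of ring C opens by retro-oxa-Michael reaction under base, which scrambles C2, and the free phenols make the compound easy to dehydrogenate in basic, aerated media. The real difficulties are to place the methyl ether at C6 and not at C8 (decided by which oxygen ortho to the acyl carbon becomes O1), to set the trans C2/C3 pair in absolute terms, and to acetylate the aliphatic hydroxyl alone. The key step exploits the C3 methylene group of the corresponding (2S)-flavanone, which sits between the C4 carbonyl and the C2 stereocentre of ring C: flavanone 3-hydroxylase replaces the C3 hydrogen trans to ring B by hydroxyl, and the target has the oxygenation pattern of that enzyme's natural product plus one methoxy group at C6.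

## Logic of the disconnections

The acetyl groups are dealt with first. 16 is traced back to 15 by re-forming three aryl O–acyl bonds, and 15 to 14 by cutting all four O–acyl bonds. The cut is made here because the secondary hydroxyl of 14 cannot be acetylated in preference to three phenols, whereas aryl acetates are cleaved much more easily than an alkyl acetate. The gain is that 14 needs no protecting group. The demand is a deacylation near neutral pH that leaves the C3 ester, C2 and C3 untouched.

The C3–O bond of 14 is cut next, which leads to 13. This removes one stereocentre and the only sp3-bound hydroxyl and leaves a flavanone with a single stereocentre. The forward step must oxidise C3 and not the benzylic C2, deliver oxygen trans to ring B, and tolerate three free phenols; an enzyme that does this on the parent flavanone answers all three points and, in addition, rejects the (2R) enantiomer.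

13 is traced to 12 by cutting three benzyl–oxygen bonds. The enzyme needs free phenols, but the steps before it need them masked, and benzyl ethers come off by neutral hydrogenolysis while the methyl ether at C6 stays. The forward step must not reduce the ketone, cleave the benzylic C2–O1 bond or expose the 5-hydroxyflavanone to base.

12 is cut at the bond between C2 and ring B, giving 10 and 11. Setting C2 by a catalyst-controlled carbon–carbon bond formation on a flat chromone is preferred to closing ring C by oxa-Michael addition of an open-chain enone, because that closure is reversible and, for an enone without an extra activating group, gives only modest enantioselectivity. The gain is an achiral bicyclic partner and a purchasable boronic acid, joined late. The demand is face-selective 1,4-addition to an electron-rich chromone without base.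

10 is cut at O1–C2 and C2–C3, through 9, back to 8; the carbon that becomes C2 comes from a formamide acetal. The cut is made here because 8 has only one free hydroxyl ortho to the acyl group, so that oxygen must become O1 and the methoxy group must end at C6. The forward step needs only condensation at the acetyl methyl group and an acid-induced addition–elimination.

8 is cut at the bond between ring A and the acetyl carbon, through 7, back to 6. The two free ring positions of 6 are equivalent and both are ortho to the free hydroxyl, so C-acetylation can give only one product. The demand is a Lewis acid mild enough for two aryl benzyl ethers.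

The aryl C–O bond of 6 that later becomes C8a–O1 is traced, through 5, to the formyl group of 4. This oxidative exchange of carbon for oxygen turns a purchasable 3,4,5-trioxygenated benzoate pattern into the 1,2,3,5-tetraoxygenated pattern of ring A without any selective methylation. The forward step needs migration of the aryl group rather than of hydrogen, which the para methoxy group favours.

4 goes back through 3 and 2 to 1 by two changes of oxidation level and by cutting two benzyl–oxygen bonds. 1 already holds the methyl ether between two equivalent hydroxyls, so the benzylation needs no selectivity.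

## Other disconnections considered

Alternative 1: The cut is the aryl ether bond O1–C8a. In the forward direction the open-chain bromo alcohol A2 is closed to the tricyclic acetonide A1 by CuI (monovalent copper), 1,10-phenanthroline and Cs2CO3. In A2 the future C3 and C4 oxygens are tied up as an acetonide and the future C2 hydroxyl is free. A1 is named here as a chromane, because the parent name flavan already contains the 2-phenyl group. The alkoxide binds copper, the aryl bromide adds, and reductive elimination from a trivalent copper intermediate forms the C–O bond in a six-membered closure. A2 would come from the reversed chalcone A3 by asymmetric dihydroxylation, acetonide formation and reduction of the ketone.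

- In its favour:
  - The C3 and C4 centres are set on an open chain by reagent control.
  - The ring closure touches no stereocentre.
  - No enzyme has to be produced.
  - When the C3 hydroxyl is finally acetylated the phenols are still benzyl ethers. On this point it is the better plan, since no discrimination between esters is needed.
- Against it here:
  - Ring A of A3 needs bromine meta to both benzyloxy groups, a position that direct bromination does not reach, so ring A costs at least as many steps as in the chosen route.
  - The bromide is electron-rich and ortho-substituted, and the alcohol is secondary and benzylic. Oxidation of the alcohol or loss of bromine can therefore compete with coupling.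
  - C2 depends on a substrate-controlled ketone reduction.
  - C4 arrives at the wrong oxidation level. After closure the trans-fused acetonide has to be removed and the C4 hydroxyl oxidised next to the C3 hydroxyl, before acetylation and debenzylation.
- Comparison:
  - Structure: the chosen plan is less protected and nearer the target after its key step.
  - Mechanism: the copper coupling is ordinary laboratory chemistry, whereas the chosen step depends on an enzyme accepting a new substrate.
  - Step economy: this route should be several steps longer.

Alternative 2: The cut is the C2–C3 bond. The hydroxyacetyl ketone A5 and the aldehyde A6 are joined by a dinuclear zinc catalyst made from ZnEt2 and a chiral bis(prolinol)phenol ligand. The chelated zinc enediolate of A5 adds to A6 and should give the syn diol A4 with both carbinol centres set at once. Ring C would then be closed after removal of the methoxymethyl group by a Mitsunobu reaction. This must invert the benzylic centre, (3S) in A4, to give the (2R) configuration; acetylation and hydrogenolysis would follow.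

- In its favour:
  - One catalytic C–C bond formation creates both stereocentres from two achiral pieces, and on this point it is the better plan.
  - It is equal to the chosen route in convergence.
  - The C3 oxygen is differentiated from the phenols throughout, so the final acetylation is trivial, which is again better.
- Against it here:
  - A5 is a ketone flanked by two ortho oxygen substituents and is twisted and hindered.
  - A6 is an electron-rich, weakly electrophilic aldehyde whose aldol adducts revert easily, so diastereo- and enantioselectivity may erode.
  - The para-alkoxybenzylic alcohol can ionise under Mitsunobu conditions, which would spoil the inversion and give cis/trans mixtures.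
  - A5 needs an alpha-hydroxylation and a third kind of protecting group beyond the ring A chemistry that the chosen route also needs.
- Comparison:
  - Structure: both plans fix the methoxy position through a single free ortho hydroxyl.
  - Mechanism: the aldol step is reagent-controlled but stretched on both partners, whereas the enzyme step is untested on one remote substituent.
  - Step economy: the count should be equal or one to two steps higher.

Alternative 3: The cut runs through ring A at C4a–C5 and C8–C8a. The bromo dihydropyranone A8 and the diene A9 would combine in a (4+2) cycloaddition; loss of HBr and methanol would aromatise the adduct to A7. The CH2 terminus of A9 should bond to the oxygen-bearing alkene carbon of A8 and the ketene acetal carbon to the brominated one. That would place the methoxy group at C6 and the hydroxyls at C5 and C7.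

- In its favour:
  - Ring A is made in one step with its complete oxygen pattern and no ring A protecting group.
  - The stereocentres and the acetate are set on a small ring beforehand.
  - Only one debenzylation follows.
  - In step count and in the way the methoxy position is secured this is the better plan, and it also avoids any selective deacetylation.
- Against it here:
  - A8 is a vinylogous ester and a poor partner for a very electron-rich diene.
  - The heat or Lewis acid needed may eliminate acetic acid from A8 to a pyranone or epimerise C3.
  - A9 is hydrolytically labile.
  - Aromatisation needs base or heat in the presence of the same fragile alpha-acetoxy ketone.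
  - There is no close precedent for this class of dienophile.
- Comparison:
  - Structure: this plan is the most direct.
  - Mechanism: it is the least supported of the four.
  - Step economy: it would be clearly shorter than the chosen route if the key step worked.

Key step: step 9

Remark: flavanone 3-hydroxylase is assumed to be at hand as a recombinant plant enzyme produced in Escherichia coli; it is the catalyst of step 9 and not a purchased reagent.

## Route

Step 1
Reactants: 1 methyl 3,5-dihydroxy-4-methoxybenzoate
Product: 2 methyl 3,5-bis(benzyloxy)-4-methoxybenzoate
Conditions: BnBr, K2CO3, DMF, 60 °C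
Reagents that add atoms: benzyl bromide, BrCc1ccccc1
Why: Williamson ether synthesis on two equivalent phenols; the methyl ester and the methyl ether are inert to K2CO3 in dry DMF.

Step 2
Reactants: 2 methyl 3,5-bis(benzyloxy)-4-methoxybenzoate
Product: 3 [3,5-bis(benzyloxy)-4-methoxyphenyl]methanol
Conditions: LiAlH4, THF, 0 °C to rt
Reagents that add atoms: none
Why: Hydride reduction of the ester to the primary benzylic alcohol; aryl ethers do not react.

Step 3
Reactants: 3 [3,5-bis(benzyloxy)-4-methoxyphenyl]methanol
Product: 4 3,5-bis(benzyloxy)-4-methoxybenzaldehyde
Conditions: MnO2, CH2Cl2, rt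
Reagents that add atoms: none
Why: Activated MnO2 oxidises benzylic alcohols to aldehydes and stops there.

Step 4
Reactants: 4 3,5-bis(benzyloxy)-4-methoxybenzaldehyde
Product: 6 3,5-bis(benzyloxy)-4-methoxyphenol, via aryl formate 5 (not isolated)
Conditions: mCPBA, CH2Cl2, 0 °C to rt; then K2CO3 (cat.), MeOH, rt
Reagents that add atoms: 3-chloroperbenzoic acid, OOC(=O)c1cccc(Cl)c1
Why: Baeyer–Villiger oxidation of an electron-rich benzaldehyde; the para methoxy group makes the aryl group migrate in preference to hydrogen, and the formate 5 is cleaved by methanolysis.

Step 5
Reactants: 6 3,5-bis(benzyloxy)-4-methoxyphenol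
Product: 8 1-[2,4-bis(benzyloxy)-6-hydroxy-3-methoxyphenyl]ethan-1-one, via difluoroboron chelate 7 (not isolated)
Conditions: Ac2O, BF3·OEt2, CH2Cl2, 0 °C to rt; then NaOAc, MeOH–H2O, 60 °C
Reagents that add atoms: acetic anhydride, CC(=O)OC(C)=O
Why: Friedel–Crafts acylation (with Fries rearrangement of any O-acetate) at the only free ring positions, which are equivalent and ortho to the hydroxyl; the ketone is held as chelate 7, which prevents a second acylation and is hydrolysed in the second stage.

Step 6
Reactants: 8 1-[2,4-bis(benzyloxy)-6-hydroxy-3-methoxyphenyl]ethan-1-one
Product: 10 5,7-bis(benzyloxy)-6-methoxy-4H-chromen-4-one, via enaminone 9 (not isolated)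
Conditions: Me2NCH(OMe)2, toluene, 100 °C; then conc. HCl, CH2Cl2, rt
Reagents that add atoms: N,N-dimethylformamide dimethyl acetal, COC(OC)N(C)C
Why: Condensation at the acetyl methyl group gives enaminone 9; acid then brings about conjugate addition of the only free phenol and loss of dimethylamine (addition–elimination), closing ring C as the chromone with the methoxy group at C6.

Step 7
Reactants: 10 5,7-bis(benzyloxy)-6-methoxy-4H-chromen-4-one; 11 [4-(benzyloxy)phenyl]boronic acid
Product: 12 (2S)-5,7-bis(benzyloxy)-2-[4-(benzyloxy)phenyl]-6-methoxychroman-4-one
Conditions: [Rh(OH)(cod)]2 (cat.), (S)-MeO-F12-BIPHEP (the 3,4,5-trifluorophenyl analogue of MeO-BIPHEP, cat.), toluene–H2O, 30 °C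
Reagents that add atoms: none
Why: Hayashi–Miyaura asymmetric 1,4-addition: the aryl group passes from boron to monovalent rhodium, adds across C2=C3 on the face chosen by the electron-poor chiral bisphosphine, and water protonates the rhodium enolate, all without base so that ring C cannot open. By the stereochemical model for cyclic enones the (S)-ligand should give (2S); if the chromone responds in the opposite sense the (R)-ligand is used, and step 9 accepts only the (2S) enantiomer in any case.

Step 8
Reactants: 12 (2S)-5,7-bis(benzyloxy)-2-[4-(benzyloxy)phenyl]-6-methoxychroman-4-one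
Product: 13 (2S)-5,7-dihydroxy-2-(4-hydroxyphenyl)-6-methoxychroman-4-one
Conditions: H2 (1 atm), Pd/C, EtOAc–MeOH, rt
Reagents that add atoms: none
Why: Hydrogenolysis of three aryl benzyl ethers under neutral conditions, stopped at full conversion; no base is present, so C2 should keep its configuration.

Step 9
Reactants: 13 (2S)-5,7-dihydroxy-2-(4-hydroxyphenyl)-6-methoxychroman-4-one
Product: 14 (2R,3R)-3,5,7-trihydroxy-2-(4-hydroxyphenyl)-6-methoxychroman-4-one
Conditions: recombinant flavanone 3-hydroxylase (cell-free extract or resting cells), FeSO4 (divalent iron), 2-oxoglutarate, sodium ascorbate, catalase, air, Tris-HCl buffer pH 7.5 with 5% DMSO, 30 °C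
Reagents that add atoms: dioxygen, O=O
Why: Flavanone 3-hydroxylase is a non-haem iron enzyme: divalent iron held by two histidines and one carboxylate binds 2-oxoglutarate and O2, and oxidative decarboxylation releases succinate and CO2 and leaves a tetravalent iron-oxo species. This species abstracts the C3 hydrogen of 13 that lies trans to ring B, and the C3 radical recombines with the iron-bound hydroxyl on the same face (rebound with retention), which forms the C3–O bond. The closest known reaction is the conversion of (2S)-naringenin into (2R,3R)-aromadendrin by the same enzyme; 13 differs only by the methoxy group at C6, remote from C3, so this is a known reaction applied to a new member of the flavanone class. No ring is closed. The new stereocentre C3 is set by the enzyme pocket, which holds the (2S)-flavanone with ring B turned away from the iron centre so that only the trans hydrogen is within reach; C2 is not touched and is called R in 14 only because the new oxygen raises the rank of C3. The step needs site selectivity for C3 over the benzylic C2–H, trans delivery, and discrimination between the C2 enantiomers; all three come from the binding mode, and the last means that any (2R) material left from step 7 is not converted and is removed with unreacted substrate. Ascorbate keeps the iron divalent, catalase removes peroxide from uncoupled turnover, and pH 7.5 keeps opening of 13 to its chalcone slow.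

Step 10
Reactants: 14 (2R,3R)-3,5,7-trihydroxy-2-(4-hydroxyphenyl)-6-methoxychroman-4-one
Product: 15 (2R,3R)-2-[4-(acetyloxy)phenyl]-6-methoxy-4-oxochromane-3,5,7-triyl triacetate
Conditions: Ac2O, pyridine, 0 °C to rt
Reagents that add atoms: acetic anhydride, CC(=O)OC(C)=O
Why: Exhaustive O-acetylation; only complete acetylation at C3 matters, because the aryl acetates are removed in step 11, and pyridine at room temperature is too weak a base to epimerise C3 or eliminate the new acetate.

Step 11
Reactants: 15 (2R,3R)-2-[4-(acetyloxy)phenyl]-6-methoxy-4-oxochromane-3,5,7-triyl triacetate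
Product: 16 (2R,3R)-5,7-dihydroxy-2-(4-hydroxyphenyl)-6-methoxy-4-oxochroman-3-yl acetate
Conditions: NH4OAc, MeOH–H2O (4:1), rt
Reagents that add atoms: none
Why: Chemoselective methanolysis of aryl acetates under buffered, nearly neutral conditions; phenoxide is a far better leaving group than the C3 alkoxide, so the alkyl acetate should stay, and the pH is too low for elimination, epimerisation or ring opening.

## Compound list

1 | methyl 3,5-dihydroxy-4-methoxybenzoate | COC(=O)c1cc(O)c(OC)c(O)c1 | starting material
2 | methyl 3,5-bis(benzyloxy)-4-methoxybenzoate | COC(=O)c1cc(OCc2ccccc2)c(OC)c(OCc2ccccc2)c1 | intermediate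
3 | [3,5-bis(benzyloxy)-4-methoxyphenyl]methanol | OCc1cc(OCc2ccccc2)c(OC)c(OCc2ccccc2)c1 | intermediate
4 | 3,5-bis(benzyloxy)-4-methoxybenzaldehyde | O=Cc1cc(OCc2ccccc2)c(OC)c(OCc2ccccc2)c1 | intermediate
5 | 3,5-bis(benzyloxy)-4-methoxyphenyl formate | O=COc1cc(OCc2ccccc2)c(OC)c(OCc2ccccc2)c1 | intermediate (not isolated)
6 | 3,5-bis(benzyloxy)-4-methoxyphenol | Oc1cc(OCc2ccccc2)c(OC)c(OCc2ccccc2)c1 | intermediate
7 | difluoroboron chelate of ketone 8 (BF2 bridging the phenolic and the carbonyl oxygen) | CC1=[O+][B-](F)(F)Oc2cc(OCc3ccccc3)c(OC)c(OCc3ccccc3)c12 | intermediate (not isolated)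
8 | 1-[2,4-bis(benzyloxy)-6-hydroxy-3-methoxyphenyl]ethan-1-one | CC(=O)c1c(O)cc(OCc2ccccc2)c(OC)c1OCc1ccccc1 | intermediate
9 | (E)-1-[2,4-bis(benzyloxy)-6-hydroxy-3-methoxyphenyl]-3-(dimethylamino)prop-2-en-1-one | COc1c(OCc2ccccc2)cc(O)c(C(=O)/C=C/N(C)C)c1OCc1ccccc1 | intermediate (not isolated)
10 | 5,7-bis(benzyloxy)-6-methoxy-4H-chromen-4-one | COc1c(OCc2ccccc2)cc2occc(=O)c2c1OCc1ccccc1 | intermediate
11 | [4-(benzyloxy)phenyl]boronic acid | OB(O)c1ccc(OCc2ccccc2)cc1 | starting material
12 | (2S)-5,7-bis(benzyloxy)-2-[4-(benzyloxy)phenyl]-6-methoxychroman-4-one | COc1c(OCc2ccccc2)cc2c(c1OCc1ccccc1)C(=O)C[C@@H](c1ccc(OCc3ccccc3)cc1)O2 | intermediate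
13 | (2S)-5,7-dihydroxy-2-(4-hydroxyphenyl)-6-methoxychroman-4-one | COc1c(O)cc2c(c1O)C(=O)C[C@@H](c1ccc(O)cc1)O2 | intermediate
14 | (2R,3R)-3,5,7-trihydroxy-2-(4-hydroxyphenyl)-6-methoxychroman-4-one | COc1c(O)cc2c(c1O)C(=O)[C@H](O)[C@@H](c1ccc(O)cc1)O2 | intermediate
15 | (2R,3R)-2-[4-(acetyloxy)phenyl]-6-methoxy-4-oxochromane-3,5,7-triyl triacetate | COc1c(OC(C)=O)cc2c(c1OC(C)=O)C(=O)[C@H](OC(C)=O)[C@@H](c1ccc(OC(C)=O)cc1)O2 | intermediate
16 | (2R,3R)-5,7-dihydroxy-2-(4-hydroxyphenyl)-6-methoxy-4-oxochroman-3-yl acetate (6-methoxyaromadendrin 3-O-acetate) | COc1c(O)cc2c(c1O)C(=O)[C@H](OC(C)=O)[C@@H](c1ccc(O)cc1)O2 | target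

## Step count and least certain steps

Total: 11 steps. Longest linear sequence: 11 steps, from 1 to 16; 11 is purchased and enters at step 7.

Step 9 (key step). The likeliest failure is slow or no turnover, because the methoxy group at C6 may not fit the part of the pocket that binds ring A. Uncoupled consumption of 2-oxoglutarate would then inactivate the enzyme, and some further desaturation towards the flavonol is also possible. The fallback is chemical and sets out from 12. Enolisation with LiN(SiMe3)2 in the presence of Me3SiCl (THF, −78 °C, internal quench to limit opening of ring C) should give the silyl enol ether (2S)-{[5,7-bis(benzyloxy)-2-[4-(benzyloxy)phenyl]-6-methoxy-2H-chromen-4-yl]oxy}trimethylsilane F1. Rubottom oxidation with dimethyldioxirane in acetone at low temperature, with attack anti to ring B and cleavage of the silyl group on work-up, should give (2R,3R)-5,7-bis(benzyloxy)-2-[4-(benzyloxy)phenyl]-3-hydroxy-6-methoxychroman-4-one F2. Hydrogenolysis (H2, Pd/C) brings the route back at 14.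

Step 5. The Lewis acid may remove or shift the benzyl group next to the new carbonyl through chelation, or the reaction may stop at O-acetylation. The fallback sets out from 6. Ortho-formylation with MgCl2, Et3N and paraformaldehyde in MeCN (Casnati–Skattebøl conditions) should give 2,4-bis(benzyloxy)-6-hydroxy-3-methoxybenzaldehyde F3. Excess MeMgBr in THF then gives racemic 3,5-bis(benzyloxy)-2-(1-hydroxyethyl)-4-methoxyphenol F4, and MnO2 in CH2Cl2 oxidises the benzylic alcohol, returning to the route at 8.

Step 7. Carbometalation of the electron-rich chromone may be slower than protodeboronation of 11, and facial selectivity may be insufficient. The fallback sets out from 8.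
- Claisen–Schmidt condensation with 4-(benzyloxy)benzaldehyde (KOH, EtOH, rt) should give (E)-1-[2,4-bis(benzyloxy)-6-hydroxy-3-methoxyphenyl]-3-[4-(benzyloxy)phenyl]prop-2-en-1-one F5.
- NaOAc in refluxing EtOH closes it through the only free ortho hydroxyl to racemic 5,7-bis(benzyloxy)-2-[4-(benzyloxy)phenyl]-6-methoxychroman-4-one F6.
- Hydrogenolysis gives racemic 5,7-dihydroxy-2-(4-hydroxyphenyl)-6-methoxychroman-4-one F7.
- Under the conditions of step 9 the enzyme should convert only the (2S) half, so the route is rejoined at 14. The unconverted (2R) half can be equilibrated through ring opening with mild base and submitted again.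

Step 8. Over-reduction is the risk: hydrogenolysis of the benzylic C2–O1 bond, which opens ring C, or reduction of the aryl ketone. The fallback sets out from 12 and removes the benzyl groups without hydrogen, using BCl3 with pentamethylbenzene as cation scavenger in CH2Cl2 at −78 °C. The methyl ether is expected to survive at that temperature. The route is rejoined at 13 and no new intermediate arises.

Step 11. Partial loss of the C3 acetate, or incomplete cleavage of the hindered acetate at C5, would give mixtures. The fallback avoids any discrimination between esters by keeping the phenols as benzyl ethers until after acetylation. It sets out from 12, passes through the silyl enol ether F1 and the protected dihydroflavonol F2 described under step 9, and acetylates F2 (Ac2O, pyridine, DMAP) to (2R,3R)-5,7-bis(benzyloxy)-2-[4-(benzyloxy)phenyl]-6-methoxy-4-oxochroman-3-yl acetate F8. Hydrogenolysis (H2, Pd/C, EtOAc) then leaves the alkyl acetate in place and reaches the route again at 16.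

## Further compounds

F1 | step 9 | (2S)-{[5,7-bis(benzyloxy)-2-[4-(benzyloxy)phenyl]-6-methoxy-2H-chromen-4-yl]oxy}trimethylsilane | COc1c(OCc2ccccc2)cc2c(c1OCc1ccccc1)C(O[Si](C)(C)C)=C[C@@H](c1ccc(OCc3ccccc3)cc1)O2
F2 | step 9 | (2R,3R)-5,7-bis(benzyloxy)-2-[4-(benzyloxy)phenyl]-3-hydroxy-6-methoxychroman-4-one | COc1c(OCc2ccccc2)cc2c(c1OCc1ccccc1)C(=O)[C@H](O)[C@@H](c1ccc(OCc3ccccc3)cc1)O2
F3 | step 5 | 2,4-bis(benzyloxy)-6-hydroxy-3-methoxybenzaldehyde | O=Cc1c(O)cc(OCc2ccccc2)c(OC)c1OCc1ccccc1
F4 | step 5 | 3,5-bis(benzyloxy)-2-(1-hydroxyethyl)-4-methoxyphenol (racemic) | CC(O)c1c(O)cc(OCc2ccccc2)c(OC)c1OCc1ccccc1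
F5 | step 7 | (E)-1-[2,4-bis(benzyloxy)-6-hydroxy-3-methoxyphenyl]-3-[4-(benzyloxy)phenyl]prop-2-en-1-one | COc1c(OCc2ccccc2)cc(O)c(C(=O)/C=C/c2ccc(OCc3ccccc3)cc2)c1OCc1ccccc1
F6 | step 7 | 5,7-bis(benzyloxy)-2-[4-(benzyloxy)phenyl]-6-methoxychroman-4-one (racemic) | COc1c(OCc2ccccc2)cc2c(c1OCc1ccccc1)C(=O)CC(c1ccc(OCc3ccccc3)cc1)O2
F7 | step 7 | 5,7-dihydroxy-2-(4-hydroxyphenyl)-6-methoxychroman-4-one (racemic) | COc1c(O)cc2c(c1O)C(=O)CC(c1ccc(O)cc1)O2
F0 | step 8 | none | none
F8 | step 11 | (2R,3R)-5,7-bis(benzyloxy)-2-[4-(benzyloxy)phenyl]-6-methoxy-4-oxochroman-3-yl acetate | COc1c(OCc2ccccc2)cc2c(c1OCc1ccccc1)C(=O)[C@H](OC(C)=O)[C@@H](c1ccc(OCc3ccccc3)cc1)O2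
A1 | alternative 1 | (2R,3R,4R)-5,7-bis(benzyloxy)-2-[4-(benzyloxy)phenyl]-6-methoxychromane-3,4-diol 3,4-acetonide (2,3-trans, 3,4-trans) | COc1c(OCc3ccccc3)cc2c(c1OCc1ccccc1)[C@H]1OC(C)(C)O[C@@H]1[C@@H](c1ccc(OCc3ccccc3)cc1)O2
A2 | alternative 1 | (R)-[4-(benzyloxy)phenyl]{(4R,5R)-5-[2,4-bis(benzyloxy)-6-bromo-3-methoxyphenyl]-2,2-dimethyl-1,3-dioxolan-4-yl}methanol | COc1c(OCc3ccccc3)cc(Br)c(c1OCc1ccccc1)[C@H]1OC(C)(C)O[C@@H]1[C@@H](c1ccc(OCc3ccccc3)cc1)O
A3 | alternative 1 | (E)-3-[2,4-bis(benzyloxy)-6-bromo-3-methoxyphenyl]-1-[4-(benzyloxy)phenyl]prop-2-en-1-one | COc1c(OCc2ccccc2)cc(Br)c(/C=C/C(=O)c2ccc(OCc3ccccc3)cc2)c1OCc1ccccc1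
A4 | alternative 2 | (2R,3S)-1-[2,4-bis(benzyloxy)-3-methoxy-6-(methoxymethoxy)phenyl]-3-[4-(benzyloxy)phenyl]-2,3-dihydroxypropan-1-one | COCOc1cc(OCc2ccccc2)c(OC)c(OCc2ccccc2)c1C(=O)[C@H](O)[C@@H](O)c1ccc(OCc2ccccc2)cc1
A5 | alternative 2 | 1-[2,4-bis(benzyloxy)-3-methoxy-6-(methoxymethoxy)phenyl]-2-hydroxyethan-1-one | COCOc1cc(OCc2ccccc2)c(OC)c(OCc2ccccc2)c1C(=O)CO
A6 | alternative 2 | 4-(benzyloxy)benzaldehyde | O=Cc1ccc(OCc2ccccc2)cc1
A7 | alternative 3 | (2R,3R)-2-[4-(benzyloxy)phenyl]-5,7-dihydroxy-6-methoxy-4-oxochroman-3-yl acetate | COc1c(O)cc2c(c1O)C(=O)[C@H](OC(C)=O)[C@@H](c1ccc(OCc3ccccc3)cc1)O2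
A8 | alternative 3 | (2R,3R)-2-[4-(benzyloxy)phenyl]-5-bromo-4-oxo-3,4-dihydro-2H-pyran-3-yl acetate | BrC1=CO[C@H](c2ccc(OCc3ccccc3)cc2)[C@@H](OC(C)=O)C1=O
A9 | alternative 3 | 1,2-dimethoxy-1,3-bis(trimethylsilyloxy)buta-1,3-diene | C=C(O[Si](C)(C)C)C(OC)=C(OC)O[Si](C)(C)C
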